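Readings and results stem from a simulated flask with made-up constants, noise included.

**Early times.** In the first 1.00 h of Saturday's run Q fell to 30.7% of its charge, which in logarithms is 0.513 of a power of ten. At that pace Q would fall by a factor of 10 in 1.95 h. I called this reading the decade time: the time for Q to drop one power of ten at its starting pace, treated as pseudo-first-order with cZ near 36 mM. Later Q went more slowly, with 2.9% left at 5.00 h, so the measure belongs to the start of Saturday's run.

| flask | Q | Z | temperature | remark | time |
|---|---|---|---|---|---|
| Saturday's | 6 mM | 36 mM | 30 °C | run made earlier |  |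
| epsilon | 12 mM | 36.0 mM | 30 °C |  | 40 h |
| eta | 12 mM | 36.0 mM | 5 °C |  | 40 h |
| theta | 12 mM | 36.0 mM | −20 °C |  | 40 h |
| alpha | 12 mM | 36.0 mM |  | at 30 °C until 12 h, from then on at −20 °C | 40 h |

Saturday's run (percent of the Q charged)

| time / h | G / % | Q / % |
|---|---|---|
| 1.00 | 56.8 | 30.7 |
| 1.33 | 61.4 | 23.1 |
| 2.00 | 63.4 | 14.2 |
| 3.00 | 63.4 | 7.2 |
| 5.00 | 61.0 | 2.9 |
| 8.00 | 57.1 | 1.4 |
| 12.0 | 53.9 | 0.2 |

(readings scatter by 0.3 percentage points)

- the analysis behind the earlier runs scatters by 0.3 percentage points, standard deviation
- the earlier runs do not show what temperature does; that part of a forecast is a guess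

- the flask with the highest amount of G, in percent of the Q charged ("all alike" if they lie within 1.5 percentage points) (epsilon / eta / theta / alpha / all alike)
- final G, as a percentage of the Q charged, in epsilon
- final G, as a percentage of the Q charged, in eta
- final G, as a percentage of the Q charged, in theta
- final G, as a percentage of the Q charged, in alpha

**Two twins.** Alpha and epsilon have the same charges and stay alike until 12 h, which is 6.15 decade times on Saturday's reading. At that time Saturday's Q read 0.2%. What still went on in Saturday's run was a slide in G, from 57.1% at 8.00 h to 53.9% at 12.0 h. Epsilon stays warm for 28.0 h more, so I expected its G to go on sliding. Alpha should keep what it has if cold slows that slide, so I put alpha above epsilon.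

**The cold flask.** Temperature was a guess. If cold slowed theta 100 times, its 40 h would be 0.205 of a decade, so Q would stay unfinished. I therefore put alpha above theta too, and I did not place eta.

**The forecast.** It named eta, with epsilon 27%, eta 47%, theta 28% and alpha 42%. Its temperature guess reads: “Ea is about 60 kJ/mol for all steps”. It ranked eta first, a flask I had left unplaced.

**The result.** Q + Z → G (k = 3.50 M⁻¹ h⁻¹, Ea = 71.0 kJ mol⁻¹); Z + G → J (k = 0.740 M⁻¹ h⁻¹, Ea = 53.0 kJ mol⁻¹); Z + J → E (k = 14.0 M⁻¹ h⁻¹, Ea = 54.0 kJ mol⁻¹); 2 Z → D (k = 1.00 M⁻¹ h⁻¹, Ea = 66.0 kJ mol⁻¹); Q + G → L (k = 5.10 M⁻¹ h⁻¹, Ea = 56.0 kJ mol⁻¹); (constants at 5 °C)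

Alpha held the most G, 44.8%, against epsilon 40.0%, eta 38.0% and theta 16.6%. Theta still held 79% of its Q at 40.0 h. That is 0.102 of a decade, a decade time of 388 h. This is 199 times the reading from Saturday's run, or 2.30 powers of ten, which is more than my guess of 100; that run differed from theta in its Q as well as in its temperature.

**Second flask.** Theta read at 15 h comes to 0.0387 of a decade on that slowed decade time, which leaves Q at 91.5%. The computed flask holds 91% of its Q.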